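**Remarks on the chemistry**

- Numbering: eremophilane numbering throughout (ring A = C1–C5 and C10; ring B = C5–C10; C14 = methyl on C5; C15 = methyl on C4; C11–C13 = isopropenyl on C7). β is the face of the C5 methyl, α the opposite face. Acyclic and monocyclic intermediates are discussed with the labels of the atoms they become.
- Stereochemical check: 32 is 3α-acyloxy, 4β-methyl, 5β-methyl, 7α-isopropenyl, 8α-hydroxy, 9α-acyloxy, 10α-H (trans-fused). Lactone 12 (C3 = S, chain C6 cis to C3) should pass through the ring-enforced boat directly to 15 with the carboxyl cis to the C5 methyl. No equilibration at C10 is therefore planned; the two C10 epimers should be close in energy, so enolisation there is a hazard and not a remedy.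
- Correction to the precursor synthesis: unactivated internal alkynes such as but-2-yne do not undergo carbocupration, so the Z tetrasubstituted alkene is built by hydroxyl-directed carbomagnesiation of a propargylic alcohol instead.
- Assumption: the (S,S)-configured ruthenium catalyst is taken to give the (S)-carbinol 4, as with other alkyl alkynyl ketones; the mirror-image ligand would be used if the sense were reversed.

## Structural features

Compound 32 is a trans-fused decalin of the eremophilane type. Rings A and B share the C5–C10 bond; C5 is quaternary with an axial β methyl and C10 carries an α hydrogen. Seven stereocentres run without a break around the periphery, C3–C4–C5–C10–C9–C8–C7. Ring A holds an equatorial 3α ester and an equatorial 4β methyl cis to the C5 methyl. Ring B holds an all-cis triad: equatorial 7α isopropenyl, axial 8α hydroxyl, equatorial 9α ester. The fragile groups are the two (Z)-hex-2-enoates (Z to E isomerisation, conjugate addition, hydride reduction), the cis C8-hydroxy/C9-ester pair (acyl migration) and the isopropenyl group (conjugation next to a C8 carbonyl; attack by boranes, OsO4 and H2). The real difficulty is the quaternary C5 between the stereogenic C4 and C10, and the crowded axial C8 hydroxyl that must stay free while C3 and C9 are acylated. The key step exploits the fact that C5–C10 joins the quaternary carbon to a carbon whose other substituent, C9, is oxygenated. C9 can be raised to a carboxyl, C10 becomes an ester α-carbon, and C3 (reached from C10 through C1–C2) bears the oxygen that closes a δ-lactone next to a C4=C5 alkene. A [3,3] shift of that lactone's ketene acetal then makes C5–C10 and ring A together; the C3 oxygen spent in the shift returns by hydroboration of the C3=C4 bond left behind, which also sets C4.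

## Logic of the disconnections

**32 to 31.** No skeletal bond is cut; the two Z C=C bonds are traced back to C≡C. A Z-enoyl donor would isomerise under acylation catalysis, whereas an alkynoate has no geometry to lose. The gain is that the geometry problem moves to the last step. The forward step must stop at the alkene and spare the isopropenyl group.

**31 to 29 and 30.** The two ester C–O bonds at O3 and O9 are cut. This is convergent and uses one acid twice. The forward step must acylate the two equatorial hydroxyls and leave the axial C8 hydroxyl.

**29 to 28 to 27.** The silyl ethers are removed and the C8–H bond is cut, giving a C8 ketone. An axial alcohol between two equatorial neighbours is what equatorial hydride delivery gives. One stereocentre disappears and C7 becomes acidic. The forward step needs a bulky hydride that reduces faster than it enolises.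

**27 to 24 and 25.** The C7–C11 bond is cut. C7 is α to the C8 carbonyl, and an equatorial isopropenyl is the favoured arrangement. Ring B is reduced to a 9-oxygenated 8-ketone. The forward step must alkenylate once, at C7 and not C9, and the product must not slide into conjugation.

**24 to 23 to 21.** The silyl groups are removed and the C8 carbonyl is traced to a cis-8,9-diol. C8 and C9 can be told apart because C8–O is axial and C9–O equatorial. The forward step must oxidise only the axial hydroxyl of the cis pair and leave C3–OH alone.

**21 to 19.** The C3–O and C4–H bonds are cut as a syn addition to C3=C4. In the trans-decalin the axial C5 methyl blocks the β face. Two stereocentres go, and the alkene is exactly what the key step leaves. The forward step needs α-face, anti-Markovnikov addition with no other borane-reactive group present.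

**19 to 18.** The C8–C9 bond is cut. Both carbons carry oxygen and are cis, which is the signature of a pinacol coupling of a 1,6-dialdehyde. The bicycle becomes a cyclohexene. The forward step must give the cis-diol with C9–O equatorial and must not epimerise C10.

**18 to 17 to 15.** Only oxidation levels change at C8 and C9, and the silyl ether is removed. This links the dialdehyde to the acid that the key step delivers. The forward oxidation must be non-basic.

**15 to 12.** The C5–C10 bond is cut and O–C3 reconnected, which turns ring A into a δ-lactone with an exocyclic Z alkene. One carbinol centre (C3) then controls both C5 and C10. The forward step demands a boat [3,3] shift that creates a quaternary centre.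

**12 to 11 to 9.** The lactone acyl C9–O bond is cut and C9 is taken back to a terminal alkene. The carboxyl is thereby masked as a group inert to organomagnesium and palladium reagents. The forward steps need hydroboration of the terminal alkene only and oxidation of the primary alcohol only.

**9 to 6 and 7 (through 8).** The C5–C6 bond is cut. An sp2–sp3 coupling with retention carries the alkene geometry over from a vinyl iodide. The forward step must couple a hindered tetrasubstituted iodide.

**6 to 4.** The C4–C15 and C5–I bonds are cut as an anti addition across an alkyne. The carbinol oxygen fixes both regiochemistry and geometry. The forward step must carbometalate an internal alkyne.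

**4 to 3 to 1 and 2.** The C3–H bond is cut (carbinol from ketone), then the C3–C4 bond (ynone from alkyne and acyl chloride). The only stereocentre carried into the key step comes from a catalytic reduction. Both steps must leave the terminal alkene alone.

## Other disconnections considered

**Alternative 1:** Ring A is contracted to a cyclopentane. The C4–C5 bond comes from a 1,2-shift in the vinyl carbinol A2, itself made by vinyl addition to the saturated ketone of the proline-derived hydrindenedione A1. In the forward key step NBS forms a bromonium ion on the vinyl group, the C3–C5 bond migrates to C4, and the bromomethyl octalenedione A3 results. In its favour, the quaternary C5 comes from a cheap, scalable organocatalytic annulation, and the bicyclic core is reached in fewer steps than in the chosen plan; on step economy to the core this alternative is the better. The ring B enone of A3 is also an asset: dissolving-metal reduction should set the trans fusion and give a regiodefined C8–C9 enolate for oxygenation at C9. On that point it is again better than the chosen plan, which must differentiate C8 from C9 after a pinacol coupling. Against it, the vinyl nucleophile must choose the saturated ketone over the enone. C4 is set under kinetic control by the face of bromonium formation, with no clear bias; it is α to the C3 carbonyl and could be equilibrated, but loss of HBr to an exocyclic enone competes. The bromomethyl group also needs an extra reduction. Mechanistically it is a cationic shift with one centre open, whereas the chosen sigmatropic step ties C5 and C10 to one carbinol. The endgame at C7–C9 would be the same in both plans.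

**Alternative 2:** Both C9–C10 and C4–C5 are cut, leading to the acyclic aldehyde A4. In the forward step MeAlCl2 activates the aldehyde, the E trisubstituted alkene attacks through C10, and the enol silyl ether closes ring A through C4, giving the trans-decalin A5. In its favour, two rings and four stereocentres (C4, C5, C9, C10) form at once, and C7 and C8 are set on an open chain where aldol and allylation methods are strong. A5 already has the isopropenyl group and has C8 and C9 differentiated (silyl ether against free hydroxyl). On these points it is better than the chosen plan, which needs a ketone α-alkenylation, a selective diol oxidation and a selective acylation. Against it, A4 needs an E trisubstituted alkene, a geometrically pure enol ether and a syn C7/C8 pair, so its synthesis is long. The isopropenyl group is itself a π-nucleophile close to the activated aldehyde and may intercept it in a carbonyl-ene reaction. The C9 configuration depends on whether the α-silyloxy aldehyde reacts chelated or not. The chair–chair cyclisation of an E alkene is a sound way to a trans-decalin, the equal of the Claisen route in reliability of ring fusion. However, it places the whole stereochemical risk in one late step, whereas the chosen plan spreads it.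

**Alternative 3:** C4–C5 and C1–C10 are cut, giving the quinone A6 and the 2-silyloxydiene A7. In the forward step a cationic boron Lewis acid (a prolinol-derived B-aryl oxazaborolidine protonated by HNTf2) catalyses the endo Diels–Alder addition to the methyl-bearing quinone bond and gives the cis-fused adduct A8. In its favour it is convergent and catalytic in chirality from the first step. The quaternary C5 forms easily because the methoxy-bearing bond is deactivated. Ring B arrives oxygenated at C8 and C9, and C3 arrives as an enol ether. In speed to a functionalised bicycle it is better than the chosen plan. Against it, the endo rule places the C4 methyl trans to the C5 methyl and makes the ring fusion cis, so A8 has the wrong relative configuration at C4 and C10. Both centres are α to carbonyls and could be inverted by enolisation, but a favourable equilibrium is not assured. The C6 carbonyl is superfluous and must be removed next to the quaternary centre. The vinylogous ester must be converted regioselectively to the C8 ketone/C9 alcohol pattern, and C7 still needs its isopropenyl group. The two pericyclic key steps are equals in the reliability of bond formation, but the Claisen shift should set C5 and C10 in the target's configuration, whereas the cycloaddition leaves C4 and C10 to be inverted, and the chosen plan is the more economical in redox changes.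

Key step: step 7

## Route

Step 1
Reactants: 1 propyne; 2 pent-4-enoyl chloride
Product: 3 oct-7-en-2-yn-4-one
Conditions: PdCl2(PPh3)2 (2 mol %), CuI (4 mol %), Et3N (1.2 equiv), THF, 0 °C → rt
Reagents that add atoms: none
Why: Acyl Sonogashira coupling; the copper acetylide of propyne transmetalates to the acylpalladium chloride and reductive elimination gives the ynone without the over-addition that alkynyl Grignard reagents cause. The remote terminal alkene is inert.

Step 2
Reactants: 3 oct-7-en-2-yn-4-one
Product: 4 (4S)-oct-7-en-2-yn-4-ol
Conditions: Ru[(S,S)-TsNCH(Ph)CH(Ph)NH](p-cymene) (1 mol %), i-PrOH, rt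
Reagents that add atoms: none
Why: Noyori asymmetric transfer hydrogenation of an alkynyl ketone; hydride and proton are delivered together from the metal–ligand pair, with the alkyne acting as the π-substituent that the catalyst recognises. The C3 stereocentre (S) is set by the catalyst, and the base-free amido complex avoids conjugate addition to the ynone.

Step 3
Reactants: 4 (4S)-oct-7-en-2-yn-4-ol
Product: 6 (2Z,4S)-2-iodo-3-methylocta-2,7-dien-4-ol, via cyclic alkenylmagnesium alkoxide 5 (not isolated)
Conditions: MeMgCl (4 equiv), CuI (10 mol %), THF, −10 °C → reflux; then I2 (excess), THF, −78 → 0 °C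
Reagents that add atoms: methylmagnesium chloride, C[Mg]Cl; iodine, II
Why: Copper-catalysed anti-carbomagnesiation of a propargylic alkoxide; methyl adds to C4 and magnesium to C5, held cis to the carbinol carbon in the five-membered chelate 5. Iodinolysis with retention puts iodine cis to C3 and leaves the two methyls cis to each other; C3 is untouched.

Step 4
Reactants: 6 (2Z,4S)-2-iodo-3-methylocta-2,7-dien-4-ol; 7 tert-butyl(dimethyl)(prop-2-enyloxy)silane
Product: 9 (5S,6Z)-10-[tert-butyl(dimethyl)silyl]oxy-6,7-dimethyldeca-1,6-dien-5-ol, via B-alkyl-9-borabicyclononane 8 (not isolated)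
Conditions: 7, 9-BBN (1.0 equiv per 7), THF, rt; then 6, Pd(dppf)Cl2 (5 mol %), AsPh3 (5 mol %), Cs2CO3 (2 equiv), DMF/THF/H2O, rt → 45 °C
Reagents that add atoms: none
Why: B-alkyl Suzuki–Miyaura coupling; anti-Markovnikov hydroboration of 7 gives the primary alkylborane 8, which transmetalates after oxidative addition of the vinyl iodide. Oxidative addition and reductive elimination retain geometry, so the C6 chain takes the place of iodine, cis to C3. No B–H is left to attack the terminal alkene of 6.

Step 5
Reactants: 9 (5S,6Z)-10-[tert-butyl(dimethyl)silyl]oxy-6,7-dimethyldeca-1,6-dien-5-ol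
Product: 11 (5S,6Z)-10-[tert-butyl(dimethyl)silyl]oxy-6,7-dimethyldec-6-ene-1,5-diol, via bis-borylated adduct 10 (not isolated)
Conditions: 9-BBN (2.3 equiv), THF, 0 °C → rt; then NaOH (3 M), H2O2 (30 %), 0 °C → rt
Reagents that add atoms: hydrogen peroxide, OO
Why: Chemoselective hydroboration–oxidation; 9-BBN adds only to the monosubstituted alkene (boron at the terminal carbon, the future C9), while the tetrasubstituted alkene is too hindered. One equivalent is consumed by the hydroxyl.

Step 6
Reactants: 11 (5S,6Z)-10-[tert-butyl(dimethyl)silyl]oxy-6,7-dimethyldec-6-ene-1,5-diol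
Product: 12 (6S)-6-[(2Z)-6-{[tert-butyl(dimethyl)silyl]oxy}-3-methylhex-2-en-2-yl]oxan-2-one
Conditions: TEMPO (0.2 equiv), PhI(OAc)2 (2.5 equiv), CH2Cl2, rt
Reagents that add atoms: none
Why: Oxidative lactonisation of a 1,5-diol; the oxoammonium salt oxidises the primary alcohol much faster than the hindered secondary allylic one, the aldehyde closes to the lactol with the C3 hydroxyl, and a second oxidation gives the δ-lactone. C3 and the Z alkene are not touched.

Step 7
Reactants: 12 (6S)-6-[(2Z)-6-{[tert-butyl(dimethyl)silyl]oxy}-3-methylhex-2-en-2-yl]oxan-2-one
Product: 15 (1R,2S)-2-{3-[tert-butyl(dimethyl)silyl]oxypropyl}-2,3-dimethylcyclohex-3-ene-1-carboxylic acid, via cyclic silyl ketene acetal 13 (not isolated), via trimethylsilyl ester 14 (not isolated)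
Conditions: LiN(i-Pr)2 (1.3 equiv), Me3SiCl/Et3N (1:1, 3 equiv, present from the start), THF, −78 °C → rt; solvent change to toluene, 110 °C; then H2O/THF, AcOH, rt
Reagents that add atoms: none
Why: LiN(i-Pr)2 removes a C10 proton of the lactone in the presence of Me3SiCl and O-silylation gives the cyclic ketene acetal 13, in which C10=C9–O1–C3–C4=C5 is a 1,5-diene-type array; on heating, a concerted suprafacial [3,3] shift forms C5–C10 as O1–C3 breaks, leaving the C3=C4 bond and the silyl ester 14, which water cleaves to 15. The closest known reaction type is the Ireland–Claisen ring contraction of alkenyl-substituted lactones to cycloalkenecarboxylic acids. Ring A closes as a six-membered carbocycle by this sigmatropic contraction and not by a polar cyclisation: the two-carbon tether C1–C2 between C10 and C3 cannot span a chair, so the six reacting atoms adopt a boat inside a bicyclo[2.2.2]octane-like transition state. C5 is controlled by the (S) configuration at C3: the alkenyl group must stand axial on the lactone, so C10 can reach only one face of C4=C5, and the Z geometry turns the C6 chain toward the tether and the C14 methyl outward. C10 is controlled by the ring-locked ketene acetal geometry together with the boat, which places the carboxyl cis to the C5 methyl and trans to the C6 chain, as a trans-decalin requires. The step needs O- over C-silylation and rearrangement over self-condensation (secured by trapping the enolate as it forms), boat over chair (secured by the ring) and a concerted shift over ionisation of the allylic C–O bond (favoured by a non-polar solvent and the absence of Lewis acid).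

Step 8
Reactants: 15 (1R,2S)-2-{3-[tert-butyl(dimethyl)silyl]oxypropyl}-2,3-dimethylcyclohex-3-ene-1-carboxylic acid
Product: 17 [(1R,2S)-2-(3-hydroxypropyl)-2,3-dimethylcyclohex-3-en-1-yl]methanol, via silyl ether alcohol 16 (not isolated)
Conditions: LiAlH4 (2 equiv), THF, 0 °C → rt; then HCl (1 % in MeOH), rt
Reagents that add atoms: none
Why: Hydride reduction of the acid to the primary alcohol, then acid-catalysed methanolysis of the primary silyl ether. No stereocentre is involved and the trisubstituted alkene tolerates dilute acid.

Step 9
Reactants: 17 [(1R,2S)-2-(3-hydroxypropyl)-2,3-dimethylcyclohex-3-en-1-yl]methanol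
Product: 18 (1R,2S)-2,3-dimethyl-2-(3-oxopropyl)cyclohex-3-ene-1-carbaldehyde
Conditions: Dess–Martin periodinane (2.4 equiv), NaHCO3, CH2Cl2, 0 °C → rt; used at once
Reagents that add atoms: none
Why: Double oxidation with a hypervalent iodine reagent under buffered, non-basic conditions, chosen so that the C10 aldehyde next to the quaternary centre is not enolised.

Step 10
Reactants: 18 (1R,2S)-2,3-dimethyl-2-(3-oxopropyl)cyclohex-3-ene-1-carbaldehyde
Product: 19 11,12,13-trinoreremophil-3-ene-8α,9α-diol (5β-methyl; 10α-H; trans-fused)
Conditions: SmI2 (3 equiv), t-BuOH (2.2 equiv), THF, −78 °C → rt, slow addition of 18 (final 0.005 M)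
Reagents that add atoms: none
Why: Intramolecular pinacol coupling; single-electron transfer gives a ketyl that closes ring B on the second aldehyde through a samarium-bridged chair, which makes the two oxygens cis. C9–O should be equatorial (α) because an axial C9–O would clash with the axial C5 methyl, so C8–O is axial (α); the trans fusion follows from 15.

Step 11
Reactants: 19 11,12,13-trinoreremophil-3-ene-8α,9α-diol
Product: 21 11,12,13-trinoreremophilane-3α,8α,9α-triol (4β-methyl; 5β-methyl; 10α-H), via organoborane 20 (not isolated)
Conditions: BH3·SMe2 (4 equiv), THF, 0 °C → rt; then NaOH (3 M), H2O2 (30 %), 0 → 40 °C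
Reagents that add atoms: hydrogen peroxide, OO
Why: Hydroboration–oxidation of the trisubstituted C3=C4 bond; boron goes to the less substituted C3 and H to C4 in a syn addition from the α face, away from the axial C5 methyl. This gives the 3α hydroxyl and the 4β methyl, both equatorial; the diol is carried as borate esters and freed on work-up.

Step 12
Reactants: 21 11,12,13-trinoreremophilane-3α,8α,9α-triol
Product: 23 3α,9α-dihydroxy-11,12,13-trinoreremophilan-8-one, via dibutylstannylene acetal 22 (not isolated)
Conditions: Bu2SnO (1.05 equiv), toluene, reflux with azeotropic removal of water; then Br2 (1.0 equiv), CH2Cl2, 4 Å molecular sieves, rt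
Reagents that add atoms: none
Why: Brominolysis of the stannylene acetal of a cis-1,2-diol, a known regioselective diol oxidation in which the axial oxygen of the cis pair becomes the carbonyl. Only the 8,9-diol forms the five-membered stannylene, so the isolated C3 hydroxyl is not oxidised and the equatorial C9 hydroxyl is kept.

Step 13
Reactants: 23 3α,9α-dihydroxy-11,12,13-trinoreremophilan-8-one
Product: 24 3α,9α-bis(triethylsilyloxy)-11,12,13-trinoreremophilan-8-one
Conditions: Et3SiCl (2.6 equiv), imidazole (5 equiv), DMAP (0.1 equiv), DMF, 0 °C → rt
Reagents that add atoms: chlorotriethylsilane, CC[Si](Cl)(CC)CC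
Why: Silylation of two equatorial secondary hydroxyls; the ethers withstand amide bases, palladium catalysis and borohydrides and can be removed later without acid strong enough to harm the isopropenyl group.

Step 14
Reactants: 24 3α,9α-bis(triethylsilyloxy)-11,12,13-trinoreremophilan-8-one; 25 2-bromopropene
Product: 27 (7βH)-3α,9α-bis(triethylsilyloxy)eremophil-11-en-8-one, via lithium enolate 26 (not isolated)
Conditions: LiN(SiMe3)2 (2.2 equiv), THF, −78 → 0 °C; then 25 (1.5 equiv), Pd2(dba)3 (2.5 mol %), P(t-Bu)3 (6 mol %), toluene/THF, rt → 40 °C; AcOH, −78 °C
Reagents that add atoms: none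
Why: Palladium-catalysed α-alkenylation of a ketone enolate; kinetic deprotonation takes the C7 methylene and not the hindered silyloxy-bearing C9, and the enolate couples with the alkenylpalladium bromide. The product rests as its enolate until the cold quench, where axial protonation at C7 should leave the isopropenyl group equatorial (α), which is also the more stable arrangement.

Step 15
Reactants: 27 (7βH)-3α,9α-bis(triethylsilyloxy)eremophil-11-en-8-one
Product: 28 (7βH)-3α,9α-bis(triethylsilyloxy)eremophil-11-en-8α-ol
Conditions: LiBH(s-Bu)3 (1.5 equiv), THF, −78 °C; then NaOH, H2O2, 0 °C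
Reagents that add atoms: none
Why: Reduction of a cyclohexanone by a bulky trialkylborohydride, which attacks along the equatorial direction and gives the axial 8α alcohol, cis to both equatorial neighbours. At −78 °C the reduction should outrun enolisation of the β,γ-unsaturated ketone.

Step 16
Reactants: 28 (7βH)-3α,9α-bis(triethylsilyloxy)eremophil-11-en-8α-ol
Product: 29 (7βH)-eremophil-11-ene-3α,8α,9α-triol
Conditions: HF·pyridine, pyridine/THF, 0 °C → rt
Reagents that add atoms: none
Why: Fluoride-driven cleavage of both triethylsilyl ethers under buffered conditions that do not hydrate or isomerise the isopropenyl group. Any silyl migration between O9 and O8 in the previous step is made harmless by this global removal.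

Step 17
Reactants: 29 (7βH)-eremophil-11-ene-3α,8α,9α-triol; 30 hex-2-ynoic acid
Product: 31 (7βH)-3α,9α-bis(hex-2-ynoyloxy)eremophil-11-en-8α-ol
Conditions: 30 (2.2 equiv), DCC (2.3 equiv), DMAP (0.2 equiv), CH2Cl2, −20 → 0 °C
Reagents that add atoms: none
Why: Carbodiimide esterification; the two equatorial hydroxyls (C3, C9) should react well before the axial C8 hydroxyl, which is flanked by the isopropenyl-bearing C7 and, after the first acylation, by the C9 ester. The alkynoate has no double-bond geometry to lose under DMAP catalysis.

Step 18
Reactants: 31 (7βH)-3α,9α-bis(hex-2-ynoyloxy)eremophil-11-en-8α-ol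
Product: 32 (7βH)-3α,9α-bis[(2Z)-hex-2-enoyloxy]eremophil-11-en-8α-ol (CNP0420276.1)
Conditions: H2 (1 atm), Pd/CaCO3 poisoned with Pb(OAc)2, quinoline, EtOAc, rt, stopped after 2 equiv H2
Reagents that add atoms: none
Why: Syn semi-hydrogenation of the two conjugated alkynes on a poisoned palladium surface gives the Z-enoates. The alkynes bind far more strongly than the 1,1-disubstituted isopropenyl alkene, which should survive if uptake is stopped at two equivalents.

## Compound list

1 | propyne | CC#C | starting material
2 | pent-4-enoyl chloride | C=CCCC(=O)Cl | starting material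
3 | oct-7-en-2-yn-4-one | CC#CC(=O)CCC=C | intermediate
4 | (4S)-oct-7-en-2-yn-4-ol | CC#C[C@@H](O)CCC=C | intermediate
5 | (5S)-5-(but-3-enyl)-3,4-dimethyl-2,5-dihydro-1,2-oxamagnesole | C=CCC[C@@H]1O[Mg]C(C)=C1C | intermediate (not isolated)
6 | (2Z,4S)-2-iodo-3-methylocta-2,7-dien-4-ol | C=CCC[C@H](O)/C(C)=C(/C)I | intermediate
7 | tert-butyl(dimethyl)(prop-2-enyloxy)silane | C=CCO[Si](C)(C)C(C)(C)C | starting material
8 | 9-{3-[tert-butyl(dimethyl)silyl]oxypropyl}-9-borabicyclo[3.3.1]nonane | CC(C)(C)[Si](C)(C)OCCCB1C2CCCC1CCC2 | intermediate (not isolated)
9 | (5S,6Z)-10-[tert-butyl(dimethyl)silyl]oxy-6,7-dimethyldeca-1,6-dien-5-ol | C=CCC[C@H](O)/C(C)=C(/C)CCCO[Si](C)(C)C(C)(C)C | intermediate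
10 | adduct of 9 with two 9-borabicyclononane units (C1 alkylborane, O5 borinate) | B1(CCCC[C@H](OB2C3CCCC2CCC3)/C(C)=C(/C)CCCO[Si](C)(C)C(C)(C)C)C2CCCC1CCC2 | intermediate (not isolated)
11 | (5S,6Z)-10-[tert-butyl(dimethyl)silyl]oxy-6,7-dimethyldec-6-ene-1,5-diol | OCCCC[C@H](O)/C(C)=C(/C)CCCO[Si](C)(C)C(C)(C)C | intermediate
12 | (6S)-6-[(2Z)-6-{[tert-butyl(dimethyl)silyl]oxy}-3-methylhex-2-en-2-yl]oxan-2-one | O=C1CCC[C@H](O1)/C(C)=C(/C)CCCO[Si](C)(C)C(C)(C)C | intermediate (key-step precursor)
13 | (2S)-2-[(2Z)-6-{[tert-butyl(dimethyl)silyl]oxy}-3-methylhex-2-en-2-yl]-6-(trimethylsilyloxy)-3,4-dihydro-2H-pyran | C[Si](C)(C)OC1=CCC[C@H](O1)/C(C)=C(/C)CCCO[Si](C)(C)C(C)(C)C | intermediate (not isolated)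
14 | trimethylsilyl (1R,2S)-2-{3-[tert-butyl(dimethyl)silyl]oxypropyl}-2,3-dimethylcyclohex-3-ene-1-carboxylate | C[Si](C)(C)OC(=O)[C@@H]1CCC=C(C)[C@@]1(C)CCCO[Si](C)(C)C(C)(C)C | intermediate (not isolated)
15 | (1R,2S)-2-{3-[tert-butyl(dimethyl)silyl]oxypropyl}-2,3-dimethylcyclohex-3-ene-1-carboxylic acid | OC(=O)[C@@H]1CCC=C(C)[C@@]1(C)CCCO[Si](C)(C)C(C)(C)C | intermediate (key-step product)
16 | [(1R,2S)-2-{3-[tert-butyl(dimethyl)silyl]oxypropyl}-2,3-dimethylcyclohex-3-en-1-yl]methanol | OC[C@@H]1CCC=C(C)[C@@]1(C)CCCO[Si](C)(C)C(C)(C)C | intermediate (not isolated)
17 | [(1R,2S)-2-(3-hydroxypropyl)-2,3-dimethylcyclohex-3-en-1-yl]methanol | OC[C@@H]1CCC=C(C)[C@@]1(C)CCCO | intermediate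
18 | (1R,2S)-2,3-dimethyl-2-(3-oxopropyl)cyclohex-3-ene-1-carbaldehyde | O=C[C@@H]1CCC=C(C)[C@@]1(C)CCC=O | intermediate
19 | 11,12,13-trinoreremophil-3-ene-8α,9α-diol (5β-methyl; 10α-H) | C1C[C@]2(C)C(C)=CCC[C@H]2[C@H](O)[C@@H]1O | intermediate
20 | 3α-boryl-11,12,13-trinoreremophilane-8α,9α-diyl cyclic borate (4β-methyl) | C1C[C@]2(C)[C@@H](C)[C@H](B)CC[C@H]2[C@@H]3OBO[C@H]13 | intermediate (not isolated)
21 | 11,12,13-trinoreremophilane-3α,8α,9α-triol (4β-methyl; 5β-methyl; 10α-H) | C1C[C@]2(C)[C@@H](C)[C@H](O)CC[C@H]2[C@H](O)[C@@H]1O | intermediate
22 | 8α,9α-O-dibutylstannylene acetal of 21 | C1C[C@]2(C)[C@@H](C)[C@H](O)CC[C@H]2[C@@H]3O[Sn](CCCC)(CCCC)O[C@H]13 | intermediate (not isolated)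
23 | 3α,9α-dihydroxy-11,12,13-trinoreremophilan-8-one | C1C[C@]2(C)[C@@H](C)[C@H](O)CC[C@H]2[C@H](O)C1=O | intermediate
24 | 3α,9α-bis(triethylsilyloxy)-11,12,13-trinoreremophilan-8-one | C1C[C@]2(C)[C@@H](C)[C@H](O[Si](CC)(CC)CC)CC[C@H]2[C@H](O[Si](CC)(CC)CC)C1=O | intermediate
25 | 2-bromopropene | CC(Br)=C | starting material
26 | lithium 7(8)-enolate of 24 | [Li]OC1=CC[C@]2(C)[C@@H](C)[C@H](O[Si](CC)(CC)CC)CC[C@H]2[C@@H]1O[Si](CC)(CC)CC | intermediate (not isolated)
27 | (7βH)-3α,9α-bis(triethylsilyloxy)eremophil-11-en-8-one | C=C(C)[C@@H]1C[C@]2(C)[C@@H](C)[C@H](O[Si](CC)(CC)CC)CC[C@H]2[C@H](O[Si](CC)(CC)CC)C1=O | intermediate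
28 | (7βH)-3α,9α-bis(triethylsilyloxy)eremophil-11-en-8α-ol | C=C(C)[C@@H]1C[C@]2(C)[C@@H](C)[C@H](O[Si](CC)(CC)CC)CC[C@H]2[C@H](O[Si](CC)(CC)CC)[C@@H]1O | intermediate
29 | (7βH)-eremophil-11-ene-3α,8α,9α-triol | C=C(C)[C@@H]1C[C@]2(C)[C@@H](C)[C@H](O)CC[C@H]2[C@H](O)[C@@H]1O | intermediate
30 | hex-2-ynoic acid | CCCC#CC(=O)O | starting material
31 | (7βH)-3α,9α-bis(hex-2-ynoyloxy)eremophil-11-en-8α-ol | C=C(C)[C@@H]1C[C@]2(C)[C@@H](C)[C@H](OC(=O)C#CCCC)CC[C@H]2[C@H](OC(=O)C#CCCC)[C@@H]1O | intermediate
32 | (7βH)-3α,9α-bis[(2Z)-hex-2-enoyloxy]eremophil-11-en-8α-ol (CNP0420276.1) | C=C(C)[C@@H]1C[C@]2(C)[C@@H](C)[C@H](OC(=O)/C=C\CCC)CC[C@H]2[C@H](OC(=O)/C=C\CCC)[C@@H]1O | target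

## Step count and least certain steps

Total: 18 steps. Longest linear sequence: 18 steps from 1 and 2. Compounds 7, 25 and 30 are purchased, and 8 is made in the flask.

**Step 7 (key step).** The [3,3] shift may be slow or fail, because the boat forces the C2 and C6 methylenes together while a quaternary centre forms. The ketene acetal may instead be lost through C-silylation, self-condensation of the enolate, or ionisation of the allylic C–O bond with loss of chirality transfer. Fallback, from 9 back to 15: 9 would be esterified with hex-5-enoic acid under Mitsunobu conditions (PPh3, diisopropyl azodicarboxylate), inverting C3, to give hex-5-enoate ester F1. An open-chain Ireland–Claisen rearrangement through a chair (LiN(i-Pr)2, THF/DMPU, Me3SiCl, so that the enolate has its alkyl chain cis to the metal-bound oxygen) should pass the inverted carbinol configuration to C5 and C10 and give the dienyl acid F2. Ring-closing metathesis with the second-generation Grubbs catalyst between the vinyl group on the C10 side chain and the trisubstituted C4 alkene then closes ring A, with loss of hexa-1,5-diene, and returns 15.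

**Step 3.** Carbomagnesiation of the internal alkyne may stall, or the chelate may be protonated instead of iodinated, because methyl transfer to a disubstituted alkyne is slow. Fallback, from 2 back to 9: 2 would be coupled with tert-butyl(dimethyl)(pent-4-ynyloxy)silane under the conditions of step 1 to give ynone F3, and reduced as in step 2 to propargylic alcohol F4. Alkoxide-directed syn-methylmagnesiation (MeMgBr, Fe(acac)3 catalyst, THF), followed by copper-catalysed methylation of the alkenylmagnesium species with MeI, would place two cis methyls on the alkyne and give 9 directly, without 6 or the cross-coupling.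

**Step 10.** Intermolecular coupling, simple reduction to 17, formation of a trans-diol, or enolisation of the C10 aldehyde before coupling may lower the yield or the stereochemical purity. Fallback, from 18 back to 19: reductive carbonyl coupling with low-valent titanium (TiCl3, Zn–Cu, dimethoxyethane, reflux; McMurry reaction) would give the diene F5. Dihydroxylation with OsO4/N-methylmorpholine N-oxide should then occur at the less hindered disubstituted C8=C9 bond from the α face and return 19; competing attack at the hindered C3=C4 bond is the weak point of this detour.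

**Step 12.** Oxidation at the wrong oxygen, over-oxidation to the diketone, or migration of the carbonyl to C9 through the enediol (with scrambling of C10) may occur. Fallback, from 21 back to 24: selective silylation of the two equatorial hydroxyls (Et3SiCl 2.1 equiv, imidazole, DMF, −20 °C) would give the bis-silyl ether alcohol F6, and oxidation of the remaining axial C8 hydroxyl with Dess–Martin periodinane would return 24.

**Step 14.** Failure of the hindered enolate to couple, double alkenylation, enolisation toward C9, or drift of the product double bond into conjugation during work-up are the likely losses. Fallback, from 24 back to 27: aldol addition of the C7 lithium enolate (LiN(i-Pr)2, THF, −78 °C) to acetone would give the tertiary aldol F7. Dehydration (MeSO2Cl, Et3N; then DBU) would give the conjugated isopropylidene ketone F8. Deconjugation by kinetic γ-deprotonation (LiN(i-Pr)2, THF, −78 °C) and α-protonation with AcOH would return 27.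

**Step 17.** Poor site selectivity, acylation of the C8 hydroxyl, or acyl migration from O9 to O8 may give mixtures, since three secondary hydroxyls compete. Fallback, from 28 back to 31: the free C8 hydroxyl of 28 would be silylated (t-BuMe2SiOTf, 2,6-lutidine) to the tris-silyl ether F9. The two triethylsilyl ethers would be removed selectively (pyridinium p-toluenesulfonate, MeOH) to give the 8-O-silyl diol F10. Esterification with 30 as in step 17 would give the 8-O-silyl bis-ynoate F11, and HF·pyridine would return 31.

## Further compounds

F1 | step 7 | (5R,6Z)-10-[tert-butyl(dimethyl)silyl]oxy-6,7-dimethyldeca-1,6-dien-5-yl hex-5-enoate | C=CCCCC(=O)O[C@H](CCC=C)/C(C)=C(/C)CCCO[Si](C)(C)C(C)(C)C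
F2 | step 7 | (2R,3S,4E)-2-(but-3-enyl)-3-{3-[tert-butyl(dimethyl)silyl]oxypropyl}-3,4-dimethylnona-4,8-dienoic acid | OC(=O)[C@H](CCC=C)[C@](C)(CCCO[Si](C)(C)C(C)(C)C)/C(C)=C/CCC=C
F3 | step 3 | 10-[tert-butyl(dimethyl)silyl]oxydec-1-en-6-yn-5-one | C=CCCC(=O)C#CCCCO[Si](C)(C)C(C)(C)C
F4 | step 3 | (5S)-10-[tert-butyl(dimethyl)silyl]oxydec-1-en-6-yn-5-ol | C=CCC[C@H](O)C#CCCCO[Si](C)(C)C(C)(C)C
F5 | step 10 | 11,12,13-trinoreremophila-3,8-diene (5β-methyl; 10α-H) | C1C[C@]2(C)C(C)=CCC[C@H]2C=C1
F6 | step 12 | 3α,9α-bis(triethylsilyloxy)-11,12,13-trinoreremophilan-8α-ol | C1C[C@]2(C)[C@@H](C)[C@H](O[Si](CC)(CC)CC)CC[C@H]2[C@H](O[Si](CC)(CC)CC)[C@@H]1O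
F7 | step 14 | (7βH)-11-hydroxy-3α,9α-bis(triethylsilyloxy)eremophilan-8-one | CC(C)(O)[C@@H]1C[C@]2(C)[C@@H](C)[C@H](O[Si](CC)(CC)CC)CC[C@H]2[C@H](O[Si](CC)(CC)CC)C1=O
F8 | step 14 | 3α,9α-bis(triethylsilyloxy)eremophil-7(11)-en-8-one | CC(C)=C1C[C@]2(C)[C@@H](C)[C@H](O[Si](CC)(CC)CC)CC[C@H]2[C@H](O[Si](CC)(CC)CC)C1=O
F9 | step 17 | (7βH)-8α-[tert-butyl(dimethyl)silyl]oxy-3α,9α-bis(triethylsilyloxy)eremophil-11-ene | C=C(C)[C@@H]1C[C@]2(C)[C@@H](C)[C@H](O[Si](CC)(CC)CC)CC[C@H]2[C@H](O[Si](CC)(CC)CC)[C@@H]1O[Si](C)(C)C(C)(C)C
F10 | step 17 | (7βH)-8α-[tert-butyl(dimethyl)silyl]oxyeremophil-11-ene-3α,9α-diol | C=C(C)[C@@H]1C[C@]2(C)[C@@H](C)[C@H](O)CC[C@H]2[C@H](O)[C@@H]1O[Si](C)(C)C(C)(C)C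
F11 | step 17 | (7βH)-8α-[tert-butyl(dimethyl)silyl]oxy-3α,9α-bis(hex-2-ynoyloxy)eremophil-11-ene | C=C(C)[C@@H]1C[C@]2(C)[C@@H](C)[C@H](OC(=O)C#CCCC)CC[C@H]2[C@H](OC(=O)C#CCCC)[C@@H]1O[Si](C)(C)C(C)(C)C
A1 | alternative 1 | (7aS)-7a-methyl-2,3,7,7a-tetrahydro-1H-indene-1,5(6H)-dione | O=C1CCC2=CC(=O)CC[C@]12C
A2 | alternative 1 | (7aS)-1-ethenyl-1-hydroxy-7a-methyl-1,2,3,6,7,7a-hexahydro-5H-inden-5-one, hydroxyl cis to the angular methyl | C=C[C@]1(O)CCC2=CC(=O)CC[C@]12C
A3 | alternative 1 | 4-(bromomethyl)-5-methyloctal-9-ene-3,8-dione (4β-bromomethyl; 5β-methyl) | O=C1CCC2=CC(=O)CC[C@]2(C)[C@H]1CBr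
A4 | alternative 2 | (5E,9Z)-2-[tert-butyl(dimethyl)silyl]oxy-5-methyl-3-(prop-1-en-2-yl)-9-(trimethylsilyloxy)undeca-5,9-dienal, C2 and C3 configured as C8 and C7 of 32 | O=C[C@H](O[Si](C)(C)C(C)(C)C)[C@H](C(C)=C)C/C(C)=C/CC/C(O[Si](C)(C)C)=C/C
A5 | alternative 2 | (7βH)-8α-[tert-butyl(dimethyl)silyl]oxy-9α-hydroxyeremophil-11-en-3-one | C=C(C)[C@@H]1C[C@]2(C)[C@@H](C)C(=O)CC[C@H]2[C@H](O)[C@@H]1O[Si](C)(C)C(C)(C)C
A6 | alternative 3 | 2-methoxy-5-methyl-1,4-benzoquinone | COC1=CC(=O)C(C)=CC1=O
A7 | alternative 3 | (3Z)-3-[tert-butyl(dimethyl)silyl]oxypenta-1,3-diene | C=C/C(O[Si](C)(C)C(C)(C)C)=C/C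
A8 | alternative 3 | cis-fused endo adduct: 3-[tert-butyl(dimethyl)silyl]oxy-8-methoxy-4α,5β-dimethyl-10βH-octala-2,7-diene-6,9-dione | O=C1C=C(OC)C(=O)[C@H]2CC=C(O[Si](C)(C)C(C)(C)C)[C@@H](C)[C@@]12C
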